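**Retrosynthetic overview**
1. Target 15 ⇐ bis-epoxy keto lactone 14: water opens the 7,8-epoxide at C8 and the epoxide oxygen on C7 opens the 3,4-epoxide at C4 (tetrahydrofuran, formed last).
2. 14 ⇐ cembratetraenoic acid 11: threefold Shi epoxidation, then the CO2H group opens the 11,12-epoxide at C12 (ε-lactone, formed second) and the freed C11 carbinol is oxidised in the same flask.
3. 11 ⇐ open-chain C20 epoxy sulfone 6: the C1–C2 bond (the bond cembrene synthase forms from geranylgeranyl diphosphate) is closed by attack of a sulfonyl carbanion on a Sharpless epoxide with inversion (14-membered carbocycle, formed first).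
4. 6 ⇐ (2E,6E,10E)-geranylgeraniol 1, which already holds all twenty carbons and the three ring E-alkenes.
5. Ring order: carbocycle → ε-lactone → tetrahydrofuran. C1 comes from the Sharpless epoxide; C3, C4, C7, C8 and C12 come from the Shi epoxides and their inversions.

Assumption: all-E-geranylgeraniol (annatto-derived bulk terpenoid) is taken as cheap commercial material. Open-chain compounds use geranylgeranyl numbering; macrocycles use cembrane numbering (C1 carries the side chain C15–C17, C2 is the former sulfonyl carbon, C16 the oxygenated/carboxyl carbon, C17 the methyl/methylene carbon, C18–C20 the methyls on C4, C8, C12).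

**Step 1**
Reactants: 1 (2E,6E,10E)-geranylgeraniol
Product: 3 (2E,6E,10E)-geranylgeranyl phenyl sulfone, via geranylgeranyl bromide 2 (not isolated)
Conditions: PBr3 (0.4 equiv), Et2O, −10 °C; then PhSO2Na, DMF, rt
Reagents that add atoms: PBr3, BrP(Br)Br (bromine of 2 only); sodium benzenesulfinate PhSO2Na, [Na+].[O-]S(=O)c1ccccc1
Why: PBr3 converts the primary allylic alcohol into the bromide without allylic transposition and the soft sulfinate then S-alkylates it (SN2) in DMF, giving the all-E allylic sulfone that acidifies the future C2.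

**Step 2**
Reactants: 3 (2E,6E,10E)-geranylgeranyl phenyl sulfone
Product: 4 (2E,6E,10E,14E)-16-hydroxygeranylgeranyl phenyl sulfone
Conditions: SeO2 (0.2 equiv), t-BuOOH, salicylic acid (cat.), CH2Cl2, 0 °C → rt
Reagents that add atoms: tert-butyl hydroperoxide, CC(C)(C)OO (oxygen delivered through SeO2, O=[Se]=O)
Why: SeO2-catalysed allylic oxidation (ene reaction, then [2,3]-sigmatropic shift) is selective for the E-methyl group of the terminal, most electron-rich trisubstituted alkene and gives the E-allylic alcohol, with no stereocentre formed (moderate yield, recovered 3 is recycled).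

**Step 3**
Reactants: 4 (2E,6E,10E,14E)-16-hydroxygeranylgeranyl phenyl sulfone
Product: 6 (2E,6E,10E,14R,15R)-14,15-epoxy-16-(triethylsilyloxy)geranylgeranyl phenyl sulfone, via epoxy alcohol 5 (not isolated)
Conditions: Ti(OiPr)4 (10 mol %), D-(−)-diethyl tartrate (12 mol %), t-BuOOH, 4 Å MS, CH2Cl2, −20 °C; then Et3N, Et3SiCl, DMAP (cat.), −20 → 0 °C
Reagents that add atoms: tert-butyl hydroperoxide, CC(C)(C)OO; chlorotriethylsilane, CC[Si](Cl)(CC)CC
Why: Sharpless asymmetric epoxidation of the E-2-methyl allylic alcohol with the D-(−)-tartrate catalyst delivers oxygen to one face only and sets C14 and C15 as R,R (other alkenes lack an allylic hydroxyl and are untouched), and in-flask silylation then masks the primary alcohol.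

**Step 4**
Reactants: 6 (2E,6E,10E,14R,15R)-14,15-epoxy-16-(triethylsilyloxy)geranylgeranyl phenyl sulfone
Product: 7 (1S,15S)-2-(phenylsulfonyl)-16-(triethylsilyloxy)cembra-3E,7E,11E-trien-15-ol (C2 epimers)
Conditions: LiN(iPr)2 (1.2 equiv), THF (0.003 M, slow addition of 6), −78 → 0 °C; AcOH quench
Reagents that add atoms: none
Why: Kodama-type macrocyclisation in which the lithiated allylic sulfone (α-carbanion, future C2) opens the trisubstituted epoxide by intramolecular SN2 attack at its secondary carbon (future C1) under high dilution, forming the C1–C2 bond of cembrene biosynthesis with reversed polarity and fixing C1 by clean inversion of the Sharpless centre (the descriptor reads 1S only because the sulfonyl carbon outranks C15), while C2 forms as an inconsequential epimer mixture.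

**Step 5**
Reactants: 7 (1S,15S)-2-(phenylsulfonyl)-16-(triethylsilyloxy)cembra-3E,7E,11E-trien-15-ol
Product: 8 (1S)-2-(phenylsulfonyl)-16-(triethylsilyloxy)cembra-3E,7E,11E,15(17)-tetraene (C2 epimers)
Conditions: SOCl2, pyridine, CH2Cl2, −40 → 0 °C
Reagents that add atoms: none
Why: E2 dehydration of the tertiary chlorosulfite by pyridine takes a proton preferentially from the unhindered C17 methyl group (three hydrogens) and not from the crowded C1–H (inductively deactivated by the neighbouring sulfonyl carbon) or the C16 hydrogens (deactivated by the silyloxy group), giving the 1,1-disubstituted alkene without touching a stereocentre.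

**Step 6**
Reactants: 8 (1S)-2-(phenylsulfonyl)-16-(triethylsilyloxy)cembra-3E,7E,11E,15(17)-tetraene
Product: 9 (1R)-16-(triethylsilyloxy)cembra-3E,7E,11E,15(17)-tetraene
Conditions: PdCl2[Ph2P(CH2)3PPh2] (5 mol %), LiBHEt3, THF, 0 °C
Reagents that add atoms: none
Why: palladium-catalysed reductive desulfonylation (Inomata–Kotake) ionises the allylic sulfone to a π-allyl complex that takes hydride at the less substituted terminus C2, so the 3E trisubstituted alkene stays in place and both C2 epimers converge on one compound (C1 unchanged in space, now 1R by priority).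

**Step 7**
Reactants: 9 (1R)-16-(triethylsilyloxy)cembra-3E,7E,11E,15(17)-tetraene
Product: 11 (1R)-cembra-3E,7E,11E,15(17)-tetraen-16-oic acid, via enal 10 (not isolated)
Conditions: (COCl)2, DMSO, CH2Cl2, −78 → −40 °C; Et3N, → rt; then NaClO2, NaH2PO4, 2-methyl-2-butene, t-BuOH/H2O, rt
Reagents that add atoms: sodium chlorite NaClO2, [Na+].[O-]Cl=O
Why: under Swern conditions a primary triethylsilyl ether is desilylated by the chlorosulfonium salt and oxidised directly to the aldehyde, and Pinnick oxidation (2-methyl-2-butene shields the trisubstituted alkenes from HOCl) turns the 2-substituted acrolein into the acrylic acid without affecting C1.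

**Step 8**
Reactants: 11 (1R)-cembra-3E,7E,11E,15(17)-tetraen-16-oic acid
Product: 14 (1R,3S,4S,7S,8S,12R)-3,4:7,8-diepoxy-11-oxocembr-15(17)-en-16,12-olide, via tris-epoxy acid 12 (not isolated), via hydroxy lactone 13 (not isolated)
Conditions: ent-Shi ketone (L-series, from L-sorbose; 0.3 equiv per alkene), KHSO5 (as 2KHSO5·KHSO4·K2SO4), K2CO3, Bu4NHSO4, MeCN/CH2(OMe)2/aq. Na2B4O7, 0 °C; then NaH2PO4 to pH 5, extract into CH2Cl2 at 0 °C; Dess–Martin periodinane, 0 °C → rt
Reagents that add atoms: potassium peroxymonosulfate KHSO5, [K+].[O-]S(=O)(=O)OO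
Why: Proposed new method: Shi epoxidation with the L-series ketone gives the S,S epoxide of each E-trisubstituted alkene through its spiro transition state (the electron-poor acrylate is inert); on liberation of the acid the carboxyl group opens the 11,12-epoxide 7-exo at the tertiary carbon C12 with inversion (12R, the sinulariolide-type ε-lactone closure), and the freed C11 carbinol is oxidised at once by the periodinane so that it cannot add to the 7,8-epoxide; the closest known reactions are epoxy-acid lactonisation and Dess–Martin oxidation, merged here in one flask.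

**Step 9**
Reactants: 14 (1R,3S,4S,7S,8S,12R)-3,4:7,8-diepoxy-11-oxocembr-15(17)-en-16,12-olide
Product: 15 (1R,3S,4R,7S,8R,12R)-4,7-epoxy-3,8-dihydroxy-11-oxocembr-15(17)-en-16,12-olide (CNP0266269.2)
Conditions: camphorsulfonic acid (10 mol %), THF/H2O (5:1), 0 °C → rt
Reagents that add atoms: water, O
Why: acid-catalysed epoxide-opening cascade as in the presumed biosynthesis, in which the 7,8-epoxide (assisted by the C11 carbonyl through a five-membered oxocarbenium) is opened by water at its tertiary carbon C8 with inversion (8R) and its oxygen attacks the tertiary carbon C4 of the 3,4-epoxide 5-exo with inversion (4R), giving the cis-2,5-disubstituted tetrahydrofuran with 3S and 7S retained.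

**Compound list**
1 | (2E,6E,10E)-geranylgeraniol | CC(C)=CCC/C(C)=C/CC/C(C)=C/CC/C(C)=C/CO | starting material
2 | (2E,6E,10E)-geranylgeranyl bromide | CC(C)=CCC/C(C)=C/CC/C(C)=C/CC/C(C)=C/CBr | intermediate
3 | (2E,6E,10E)-geranylgeranyl phenyl sulfone | CC(C)=CCC/C(C)=C/CC/C(C)=C/CC/C(C)=C/CS(=O)(=O)c1ccccc1 | intermediate
4 | (2E,6E,10E,14E)-16-hydroxygeranylgeranyl phenyl sulfone | OC/C(C)=C/CC/C(C)=C/CC/C(C)=C/CC/C(C)=C/CS(=O)(=O)c1ccccc1 | intermediate
5 | (2E,6E,10E,14R,15R)-14,15-epoxy-16-hydroxygeranylgeranyl phenyl sulfone | OC[C@@]1(C)O[C@@H]1CC/C(C)=C/CC/C(C)=C/CC/C(C)=C/CS(=O)(=O)c1ccccc1 | intermediate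
6 | (2E,6E,10E,14R,15R)-14,15-epoxy-16-(triethylsilyloxy)geranylgeranyl phenyl sulfone | CC[Si](CC)(CC)OC[C@@]1(C)O[C@@H]1CC/C(C)=C/CC/C(C)=C/CC/C(C)=C/CS(=O)(=O)c1ccccc1 | intermediate
7 | (1S,15S)-2-(phenylsulfonyl)-16-(triethylsilyloxy)cembra-3E,7E,11E-trien-15-ol (C2 epimers) | CC[Si](CC)(CC)OC[C@@](C)(O)[C@@H]1CC/C(C)=C/CC/C(C)=C/CC/C(C)=C/C1S(=O)(=O)c1ccccc1 | intermediate
8 | (1S)-2-(phenylsulfonyl)-16-(triethylsilyloxy)cembra-3E,7E,11E,15(17)-tetraene (C2 epimers) | C=C(CO[Si](CC)(CC)CC)[C@@H]1CC/C(C)=C/CC/C(C)=C/CC/C(C)=C/C1S(=O)(=O)c1ccccc1 | intermediate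
9 | (1R)-16-(triethylsilyloxy)cembra-3E,7E,11E,15(17)-tetraene | C=C(CO[Si](CC)(CC)CC)[C@@H]1CC/C(C)=C/CC/C(C)=C/CC/C(C)=C/C1 | intermediate
10 | (1R)-cembra-3E,7E,11E,15(17)-tetraen-16-al | C=C(C=O)[C@@H]1CC/C(C)=C/CC/C(C)=C/CC/C(C)=C/C1 | intermediate
11 | (1R)-cembra-3E,7E,11E,15(17)-tetraen-16-oic acid | C=C(C(=O)O)[C@@H]1CC/C(C)=C/CC/C(C)=C/CC/C(C)=C/C1 | intermediate
12 | (1R,3S,4S,7S,8S,11S,12S)-3,4:7,8:11,12-triepoxycembr-15(17)-en-16-oic acid | C=C(C(=O)O)[C@@H]1CC[C@]2(C)O[C@H]2CC[C@]3(C)O[C@H]3CC[C@]4(C)O[C@H]4C1 | intermediate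
13 | (1R,3S,4S,7S,8S,11S,12R)-3,4:7,8-diepoxy-11-hydroxycembr-15(17)-en-16,12-olide | C=C1C(=O)O[C@]2(C)CC[C@@H]1C[C@@H]3O[C@@]3(C)CC[C@@H]4O[C@@]4(C)CC[C@@H]2O | intermediate
14 | (1R,3S,4S,7S,8S,12R)-3,4:7,8-diepoxy-11-oxocembr-15(17)-en-16,12-olide | C=C1C(=O)O[C@]2(C)CC[C@@H]1C[C@@H]3O[C@@]3(C)CC[C@@H]4O[C@@]4(C)CCC2=O | intermediate
15 | (1R,3S,4R,7S,8R,12R)-4,7-epoxy-3,8-dihydroxy-11-oxocembr-15(17)-en-16,12-olide | C=C1C(=O)O[C@]2(C)CC[C@@H]1C[C@H](O)[C@@]1(C)CC[C@H](O1)[C@](C)(O)CCC2=O | target

**Totals and risks**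
Total step count: 9. Longest linear sequence: 9 (one linear sequence from 1).

Most likely to fail, step 8. The acid may instead open the 3,4-epoxide (δ- or ε-lactone at C3/C4), the macrocycle may override the catalyst on one face, or the C11 carbinol may add to the 7,8-epoxide before it is oxidised. The fallback sets out from sulfone 8, whose allylic sulfonyl group switches off C3=C4. Shi epoxidation with the same ketone then touches only C7=C8 and C11=C12 and gives the 7,8:11,12-bis-epoxy sulfone F1. Na(Hg)/Na2HPO4 in MeOH/THF at −20 °C removes the sulfonyl group to give the bis-epoxy silyl ether F2. Swern oxidation followed by Ag2O/NaOH gives the bis-epoxy acid F3, kept as its sodium salt. Acidification into CH2Cl2 that holds Dess–Martin periodinane lets the acid reach only C12 and gives the 7,8-epoxy keto lactone F4, which still has the C3=C4 alkene. A second Shi epoxidation of this last trisubstituted alkene comes back to the route at 14.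

Second, step 9. Water may open the 3,4-epoxide first, a 6-endo closure may give a tetrahydropyran, or the C11 ketone may be trapped as a bicyclic ketal. The fallback also sets out from 8 and runs as above to the 7,8-epoxy keto lactone F4. Aqueous HClO4 (cat.) in THF hydrolyses its only epoxide at C8 with inversion to the (7S,8R)-diol F5. Shi epoxidation of C3=C4 then forms the (3S,4S)-epoxide next to the free C7 hydroxyl, which closes 5-exo onto C4 (camphorsulfonic acid on work-up). The order of the two ring openings is thus fixed by construction and the fallback comes back at 15.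

Third, step 5. Elimination may run towards C1 (tetrasubstituted alkene) or C16 (enol ether). The fallback sets out from 7 and replaces dehydration by an epoxide-to-allylic-alcohol isomerisation. The sulfonyl group is removed first with PdCl2[Ph2P(CH2)3PPh2]/LiBHEt3, because a sulfonyl carbanion would later open the epoxide to a cyclopropane; this gives the tertiary alcohol F6. Bu4NF gives the 15,16-diol F7. PPh3/diisopropyl azodicarboxylate closes the 15,16-epoxide F8. LiNEt2 abstracts a proton from the C17 methyl group and gives the 2-substituted allylic alcohol F9. MnO2 and then NaClO2 (through enal 10) come back to the route at 11.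

**Further compounds**
F1 | step 8 | (1S,7S,8S,11S,12S)-7,8:11,12-diepoxy-2-(phenylsulfonyl)-16-(triethylsilyloxy)cembra-3E,15(17)-diene (C2 epimers) | C=C(CO[Si](CC)(CC)CC)[C@@H]1CC[C@]2(C)O[C@H]2CC[C@]3(C)O[C@H]3CC/C(C)=C/C1S(=O)(=O)c1ccccc1
F2 | step 8 | (1R,7S,8S,11S,12S)-7,8:11,12-diepoxy-16-(triethylsilyloxy)cembra-3E,15(17)-diene | C=C(CO[Si](CC)(CC)CC)[C@@H]1CC[C@]2(C)O[C@H]2CC[C@]3(C)O[C@H]3CC/C(C)=C/C1
F3 | step 8 | (1R,7S,8S,11S,12S)-7,8:11,12-diepoxycembra-3E,15(17)-dien-16-oic acid | C=C(C(=O)O)[C@@H]1CC[C@]2(C)O[C@H]2CC[C@]3(C)O[C@H]3CC/C(C)=C/C1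
F4 | step 8 | (1R,7S,8S,12R)-7,8-epoxy-11-oxocembra-3E,15(17)-dien-16,12-olide | C=C1C(=O)O[C@]2(C)CC[C@@H]1C/C=C(C)/CC[C@@H]3O[C@@]3(C)CCC2=O
F5 | step 9 | (1R,7S,8R,12R)-7,8-dihydroxy-11-oxocembra-3E,15(17)-dien-16,12-olide | C=C1C(=O)O[C@]2(C)CC[C@@H]1C/C=C(C)/CC[C@H](O)[C@](C)(O)CCC2=O
F6 | step 5 | (1R,15S)-16-(triethylsilyloxy)cembra-3E,7E,11E-trien-15-ol | CC[Si](CC)(CC)OC[C@@](C)(O)[C@@H]1CC/C(C)=C/CC/C(C)=C/CC/C(C)=C/C1
F7 | step 5 | (1R,15S)-cembra-3E,7E,11E-triene-15,16-diol | OC[C@@](C)(O)[C@@H]1CC/C(C)=C/CC/C(C)=C/CC/C(C)=C/C1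
F8 | step 5 | (1R,15S)-15,16-epoxycembra-3E,7E,11E-triene | C[C@@]1(CO1)[C@@H]2CC/C(C)=C/CC/C(C)=C/CC/C(C)=C/C2
F9 | step 5 | (1R)-cembra-3E,7E,11E,15(17)-tetraen-16-ol | C=C(CO)[C@@H]1CC/C(C)=C/CC/C(C)=C/CC/C(C)=C/C1
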